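**Retrosynthetic overview**
1. Side-chain CH2–CH(OH) bond: ligand-controlled Cr-catalysed allylation of 3-methylbut-2-enal with a ring-bound 2-substituted allyl chloride. This is the last step and sets 4'S.
2. The allyl chloride comes from the isopropenyl carbinol, which comes from a singlet-oxygen ene reaction on an isopropylidenecyclohexane. The C1–O bond goes in late, onto an sp2 C1, anti to the axial chlorine.
3. Key bond, tertiary C4–Br: cobalt-hydride H-atom transfer to a 2-chloro-1-methylidenecyclohexane, then Br-atom transfer to the tertiary radical anti to Cl. This gives the sec-Cl/tert-Br pattern.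
4. The allylic chloride comes from Peterson methylenation of an (S)-α-chloro ketone, made by organocatalytic α-chlorination (the only source of ring chirality) after mono-Wittig reaction of cyclohexane-1,4-dione.
5. Rings: the single carbocycle is bought with the dione, so no ring is formed. C1 stays sp2 until both halogens are set, so the ring is not conformationally locked.

Assumption: for each chiral catalyst or ligand, the enantiomer that gives the drawn configuration is used. The descriptors written are the expected ones and are swapped if the first run shows the opposite sense.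

**Step 1**
Reactants: 1 cyclohexane-1,4-dione
Product: 2 4-(propan-2-ylidene)cyclohexan-1-one
Conditions: i-PrPPh3I, n-BuLi, THF, 0 °C; then 1 (3 equiv), −78 °C → rt
Reagents that add atoms: isopropyltriphenylphosphonium iodide CC(C)[P+](c1ccccc1)(c1ccccc1)c1ccccc1.[I-]
Why: Wittig olefination of one of two equivalent carbonyls (excess recoverable dione favours mono-olefination); no stereocentre forms, and the tetrasubstituted alkene keeps the future carbinol carbon sp2 so the ring stays conformationally free for steps 4 and 5.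

**Step 2**
Reactants: 2 4-(propan-2-ylidene)cyclohexan-1-one
Product: 3 (2S)-2-chloro-4-(propan-2-ylidene)cyclohexan-1-one
Conditions: NCS (1.0 equiv), trans-4,5-diphenylimidazolidine (20 mol%, one enantiomer), 2-NO2C6H4CO2H (50 mol%), MeCN, −24 °C
Reagents that add atoms: N-chlorosuccinimide O=C1CCC(=O)N1Cl
Why: Enamine-catalysed enantioselective α-chlorination, in which the two α-carbons of 2 are equivalent, enamine activation makes the α-carbon far more nucleophilic towards NCS than the alkene, and the C2-symmetric amine shields one face so that the C–Cl centre is set as S.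

**Step 3**
Reactants: 3 (2S)-2-chloro-4-(propan-2-ylidene)cyclohexan-1-one
Product: 5 (2S)-2-chloro-1-methylidene-4-(propan-2-ylidene)cyclohexane, via β-hydroxysilane 4 (not isolated)
Conditions: Me3SiCH2MgCl, LaCl3·2LiCl (30 mol%), THF, −40 °C; then 48% aq HF, MeCN, 0 °C
Reagents that add atoms: (trimethylsilyl)methylmagnesium chloride C[Si](C)(C)C[Mg]Cl
Why: Peterson olefination, in which the weakly basic La-activated Grignard adds 1,2 without enolising (racemising) the α-chloro ketone and acid-induced elimination of Me3Si/OH from 4 erases the new carbinol centre, so only the untouched S chloride remains.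

**Step 4 (key step)**
Reactants: 5 (2S)-2-chloro-1-methylidene-4-(propan-2-ylidene)cyclohexane
Product: 7 (1S,2S)-1-bromo-2-chloro-1-methyl-4-(propan-2-ylidene)cyclohexane, via tertiary β-chloroalkyl radical 6 (not isolated)
Conditions: Co(acac)2 (25 mol%), t-BuOOH (25 mol%), Et3SiH (3 equiv), TsBr (2 equiv), n-PrOH/CH2Cl2, Ar, rt, dark
Reagents that add atoms: 4-methylbenzenesulfonyl bromide Cc1ccc(cc1)S(=O)(=O)Br
Why: Cobalt-hydride hydrogen-atom-transfer (Mukaiyama-type) Markovnikov hydrobromination, in which Co–H gives H• only to the unhindered 1,1-disubstituted alkene (the tetrasubstituted one is inert, whereas ionic HBr would protonate it first), radical 6 holds its C–Cl bond axial and aligned with the SOMO while loss of Cl• is slow, and TsBr transfers Br to the face anti to chlorine, forming the tertiary C–Br bond trans-diaxial to Cl (new centre S) with a halogen regiochemistry that polar BrCl addition cannot give.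

**Step 5**
Reactants: 7 (1S,2S)-1-bromo-2-chloro-1-methyl-4-(propan-2-ylidene)cyclohexane
Product: 9 (1R,3S,4S)-4-bromo-3-chloro-4-methyl-1-(prop-1-en-2-yl)cyclohexan-1-ol, via allylic hydroperoxide 8 (not isolated)
Conditions: O2, TPP (0.5 mol%), white LED, CH2Cl2, −20 °C; then PPh3, −20 °C → rt
Reagents that add atoms: dioxygen O=O
Why: Schenck ene reaction of singlet oxygen followed by P(III) reduction, in which H is taken from an isopropylidene methyl (as in terpinolene → p-mentha-1,8-dien-4-ol) and oxygen bonds to the ring carbon from the face opposite the 1,3-related axial chlorine, setting C1 as R (OH trans to Cl, cis to Br), after which the ring flips to the chair with equatorial side chain and halogens.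

**Step 6**
Reactants: 9 (1R,3S,4S)-4-bromo-3-chloro-4-methyl-1-(prop-1-en-2-yl)cyclohexan-1-ol
Product: 10 (1R,3S,4S)-4-bromo-3-chloro-1-(3-chloroprop-1-en-2-yl)-4-methylcyclohexan-1-ol
Conditions: NCS (1.1 equiv), PhSeCl (10 mol%), CH2Cl2, 0 °C → rt, dark
Reagents that add atoms: N-chlorosuccinimide O=C1CCC(=O)N1Cl
Why: Selenium-catalysed ene-type allylic chlorination, in which the isopropenyl methyl carries the only allylic C–H bonds, the alkene transposition is degenerate, the neutral conditions avoid a free β-chloro cation next to the carbinol (semipinacol shift), and no stereocentre is touched.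

**Step 7**
Reactants: 10 (1R,3S,4S)-4-bromo-3-chloro-1-(3-chloroprop-1-en-2-yl)-4-methylcyclohexan-1-ol; 11 3-methylbut-2-enal
Product: 14 (1R,3S,4S)-4-bromo-3-chloro-1-[(4S)-4-hydroxy-6-methylhepta-1,5-dien-2-yl]-4-methylcyclohexan-1-ol, via allylchromium(III) species 12 (not isolated), via trimethylsilyl ether 13 (not isolated)
Conditions: CrCl2 (10 mol%), (S,S)-bis(oxazolinyl)carbazole ligand (12 mol%), Mn (2 equiv), TMSCl (2 equiv), i-Pr2NEt (30 mol%), THF, 0 °C; then aq citric acid, THF
Reagents that add atoms: chlorotrimethylsilane C[Si](C)(C)Cl (silyl group of 13 only, lost on work-up); chromium(II) chloride Cl[Cr]Cl (catalyst, metal of 12 only)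
Why: Catalytic asymmetric Nozaki–Hiyama–Kishi-type allylation (radical–polar crossover), in which Cr(II) reduces the activated allylic C–Cl bond by single-electron transfer far faster than the unactivated tertiary bromide, the symmetric 2-substituted allyl radical is captured as 12, 12 adds 1,2 to the Si face of 11 through a closed six-membered transition state to set the carbinol S under ligand control, Mn/TMSCl turn the catalyst over, and mild acid frees 14 from 13.

**Compound list**
1 | cyclohexane-1,4-dione | O=C1CCC(=O)CC1 | starting material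
2 | 4-(propan-2-ylidene)cyclohexan-1-one | CC(C)=C1CCC(=O)CC1 | intermediate
3 | (2S)-2-chloro-4-(propan-2-ylidene)cyclohexan-1-one | CC(C)=C1CCC(=O)[C@@H](Cl)C1 | intermediate
4 | (2S)-2-chloro-4-(propan-2-ylidene)-1-[(trimethylsilyl)methyl]cyclohexan-1-ol (both C1 epimers; not isolated) | CC(C)=C1CCC(O)(C[Si](C)(C)C)[C@@H](Cl)C1 | intermediate
5 | (2S)-2-chloro-1-methylidene-4-(propan-2-ylidene)cyclohexane | CC(C)=C1CCC(=C)[C@@H](Cl)C1 | intermediate
6 | (2S)-2-chloro-1-methyl-4-(propan-2-ylidene)cyclohexyl radical (not isolated) | CC(C)=C1CC[C](C)[C@@H](Cl)C1 | intermediate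
7 | (1S,2S)-1-bromo-2-chloro-1-methyl-4-(propan-2-ylidene)cyclohexane (Br/Cl trans) | CC(C)=C1CC[C@](C)(Br)[C@@H](Cl)C1 | intermediate
8 | (1R,3S,4S)-4-bromo-3-chloro-4-methyl-1-(prop-1-en-2-yl)cyclohexyl hydroperoxide (not isolated) | C=C(C)[C@@]1(OO)CC[C@](C)(Br)[C@@H](Cl)C1 | intermediate
9 | (1R,3S,4S)-4-bromo-3-chloro-4-methyl-1-(prop-1-en-2-yl)cyclohexan-1-ol | C=C(C)[C@@]1(O)CC[C@](C)(Br)[C@@H](Cl)C1 | intermediate
10 | (1R,3S,4S)-4-bromo-3-chloro-1-(3-chloroprop-1-en-2-yl)-4-methylcyclohexan-1-ol | C=C(CCl)[C@@]1(O)CC[C@](C)(Br)[C@@H](Cl)C1 | intermediate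
11 | 3-methylbut-2-enal | CC(C)=CC=O | starting material
12 | allylchromium(III) dichloride derived from 10 (chiral ligand omitted; not isolated) | C=C(C[Cr](Cl)Cl)[C@@]1(O)CC[C@](C)(Br)[C@@H](Cl)C1 | intermediate
13 | 4'-O-trimethylsilyl ether of 14 (not isolated) | C=C(C[C@H](O[Si](C)(C)C)C=C(C)C)[C@@]1(O)CC[C@](C)(Br)[C@@H](Cl)C1 | intermediate
14 | (1R,3S,4S)-4-bromo-3-chloro-1-[(4S)-4-hydroxy-6-methylhepta-1,5-dien-2-yl]-4-methylcyclohexan-1-ol | C=C(C[C@H](O)C=C(C)C)[C@@]1(O)CC[C@](C)(Br)[C@@H](Cl)C1 | target

**Total step count:** 7. **Longest linear sequence:** 7.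

**Steps most likely to fail**

Step 4. The risks are sulfonyl-radical addition to the methylidene group, loss of Cl• from 6, and a poor trans:cis ratio. The fallback reaches the same radical by C–O activation instead of C=C activation. It sets out from 3.
- MeMgBr with LaCl3·2LiCl gives the tertiary chlorohydrin (2S)-2-chloro-1-methyl-4-(propan-2-ylidene)cyclohexan-1-ol F1. Its carbinol epimers are irrelevant.
- Methyl chlorooxoacetate, Et3N and DMAP give methyl (2S)-2-chloro-1-methyl-4-(propan-2-ylidene)cyclohexyl oxalate F2.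
- One equivalent of CsOH gives cesium (2S)-2-chloro-1-methyl-4-(propan-2-ylidene)cyclohexyl oxalate F3.
- Visible-light photoredox oxidation (Ir photocatalyst, blue LED), using diethyl 2-bromo-2-methylmalonate as bromine-atom donor, expels two CO2 and passes through 6.

The fallback comes back to the route at 7.

Step 6. The risks are semipinacol ring expansion, chlorohydrin formation, and interference by the free tertiary OH. The fallback replaces electrophilic chlorine by an ene/[2,3] oxidation. It sets out from 9.
- SeO2 (0.5 equiv) and t-BuOOH in CH2Cl2 oxidise the only allylic methyl to (1R,3S,4S)-4-bromo-3-chloro-1-(3-hydroxyprop-1-en-2-yl)-4-methylcyclohexan-1-ol F4.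
- MsCl, collidine and LiCl in DMF at 0 °C convert the primary allylic alcohol into 2-[(1R,3S,4S)-4-bromo-3-chloro-1-hydroxy-4-methylcyclohexyl]prop-2-en-1-yl methanesulfonate F5, which chloride displaces in situ.

The fallback comes back to the route at 10.

Step 7. The risks are Cr(II)/Mn attack on the bromochloride unit, OH chelation eroding ligand control, and pinacol coupling of the enal. The fallback avoids low-valent metal reductants altogether. It sets out from 10.
- Base-free Pd2(dba)3-catalysed borylation with B2pin2 in THF gives (1R,3S,4S)-4-bromo-3-chloro-4-methyl-1-[3-(4,4,5,5-tetramethyl-1,3,2-dioxaborolan-2-yl)prop-1-en-2-yl]cyclohexan-1-ol F6.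
- Chiral phosphoric acid (TRIP, 5 mol%) catalysed allylboration of 11 in toluene at −30 °C gives the 4'-O-pinacolboryl ester of 14 F7.
- Aqueous work-up hydrolyses this ester.

The fallback comes back to the route at 14.

**Further compounds**
F1 | step 4 | (2S)-2-chloro-1-methyl-4-(propan-2-ylidene)cyclohexan-1-ol | CC(C)=C1CCC(C)(O)[C@@H](Cl)C1
F2 | step 4 | methyl (2S)-2-chloro-1-methyl-4-(propan-2-ylidene)cyclohexyl oxalate | CC(C)=C1CCC(C)(OC(=O)C(=O)OC)[C@@H](Cl)C1
F3 | step 4 | cesium (2S)-2-chloro-1-methyl-4-(propan-2-ylidene)cyclohexyl oxalate | CC(C)=C1CCC(C)(OC(=O)C(=O)[O-])[C@@H](Cl)C1.[Cs+]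
F4 | step 6 | (1R,3S,4S)-4-bromo-3-chloro-1-(3-hydroxyprop-1-en-2-yl)-4-methylcyclohexan-1-ol | C=C(CO)[C@@]1(O)CC[C@](C)(Br)[C@@H](Cl)C1
F5 | step 6 | 2-[(1R,3S,4S)-4-bromo-3-chloro-1-hydroxy-4-methylcyclohexyl]prop-2-en-1-yl methanesulfonate | C=C(COS(C)(=O)=O)[C@@]1(O)CC[C@](C)(Br)[C@@H](Cl)C1
F6 | step 7 | (1R,3S,4S)-4-bromo-3-chloro-4-methyl-1-[3-(4,4,5,5-tetramethyl-1,3,2-dioxaborolan-2-yl)prop-1-en-2-yl]cyclohexan-1-ol | C=C(CB2OC(C)(C)C(C)(C)O2)[C@@]1(O)CC[C@](C)(Br)[C@@H](Cl)C1
F7 | step 7 | 4'-O-pinacolboryl ester of 14 | C=C(C[C@H](OB2OC(C)(C)C(C)(C)O2)C=C(C)C)[C@@]1(O)CC[C@](C)(Br)[C@@H](Cl)C1
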